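Atom labels used throughout: the cyclohexene is C1–C6 (CH3 on C1, C1=C2, ring B on C3, aroyl on C4, aryl on C5); ring B is C1′–C6′ (chromenone on C1′, cyclohexene on C3′). In the systematic names, C3, C4 and C5 of this text appear as C1, C6 and C5 of the cyclohex-2-en-1-yl unit.

## The problem

Target 17 is a 1-methylcyclohexene that carries at C3 the resorcinol ring B of a 3,7-dihydroxyflavone, at C4 a 2,4-dihydroxybenzoyl group and at C5 a 2,4-dihydroxyphenyl group, in the all-trans 3R,4R,5S arrangement. This is the exo-type adduct of a chalcone and a dehydroprenyl phenol. Of the three contiguous stereocentres, C4 is α to the ketone and can be equilibrated, and the C4/C5 trans relation is what an E-enone delivers. C3 cannot be epimerised, and it alone separates 17 from its cis,trans (endo-type) isomer; the 3,5-cis relation is also the one that stepwise axial additions to a cyclohexenone do not give. The C3–C3′ bond joins a secondary allylic carbon to the arene carbon that lies between the two phenolic oxygens of ring B, a doubly ortho-substituted point of union. No stereocentre can be bought, so the absolute configuration must come from a catalyst acting on C4/C5. The seven phenols and the enolic 3-hydroxychromenone are prone to oxidation, the ring-B hydroxyls can add to C1=C2 under acid (a cannabidiol-type ether closure) or to the C4 ketone, and base epimerises C4, so the last steps must be mild. The feature that the key step uses is the allylic triad C3–C2=C1(CH3): C1 is fully substituted, so an η3-allyl–metal unit over C1–C2–C3 can be arylated only at C3 with return of the C1=C2 bond, and a C3–O bond cis to the C4 acyl group, which an endo Diels–Alder reaction of a 1-acyloxydiene gives, is turned by an inverting allyl–aryl coupling into the all-trans C3–C3′ bond.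

## Retrosynthesis

17 from 16. No skeletal bond is cut; 16 carries seven methoxymethyl (MOM) ethers and one free, ketone-chelated phenol. MOM is chosen over acetate, benzyl or silyl because it survives KOH, alkaline H2O2, organolithium and organozinc reagents and the borate Lewis acid, and because it can be removed by a silyl triflate/bipyridyl protocol without free protic acid. The forward step must free seven phenols without touching C1=C2 or C4.

16 from 14 and 8, through arylzinc 15. The C3–C3′ bond is cut. Cutting the ring bonds with ring B already in place (Alternative 1) leaves the endo/exo question open. Cutting C3–C3′ in the Friedel–Crafts sense, as in cannabidiol chemistry, leaves the position on ring B (C3′ or C5′) open and needs acid. With an aryl–metal and an allylic acetate, the position on ring B is fixed by the C–I bond of 14 and the configuration at C3 by inversion. The precursors are two halves of similar size: flavonol iodide 14 has no stereocentre, and cyclohexenyl acetate 8 has all three from one cycloaddition. The forward reaction must bond at C3 and not C1, invert cleanly, avoid loss of acetic acid across C3–C4, and tolerate the chromenone and the aryl ketone; this points to an arylzinc halide and palladium.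

8 from 5 and 7. The C3–C4 and C5–C6 bonds are cut (Diels–Alder). With acetoxy in place of the bulky aryl group on the diene terminus, the endo transition state is expected to be favoured. The 1-acetoxy and 3-methyl groups both direct the acetoxy-bearing carbon next to the acyl-bearing carbon. The 2′-hydroxychalcone allows activation as a chiral borate chelate, which sets the absolute configuration at C4/C5. The precursors are an achiral chalcone and a five-carbon diene. The forward reaction must give face and endo selectivity and leave the β-acetoxy ketone intact.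

5 from 4 and 2; 2 from 1; 4 from 3; 7 from 6. The enone C=C is cut (Claisen–Schmidt). Aldehyde 2 and ketone 4 come from commercial 1 and 3 by MOM protection (4 keeps its chelated 2-OH). Diene 7 comes from prenal 6 by enol ester exchange.

14 from 13, 12, 11 and 4; 11 from 2 through 9 and 10. The pyranone O1–C2 and C3–O bonds are cut (Algar–Flynn–Oyamada), then the enone of 12 (Claisen–Schmidt of 11 with 4), then the C3′–I bond (directed ortho-metalation of 2 between its two MOM ethers, with the aldehyde masked in the flask as 9 and lithiated to 10). The flavonol is finished before the coupling so that alkaline H2O2 never meets the o-hydroxyaryl ketone of the core (Dakin oxidation) and so that the route is convergent. Compounds 2 and 4 each serve both halves.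

## Roads not taken

Alternative 1: Cut C3–C4 and C5–C6 with ring B on the diene. This is the most obvious plan: a borate-catalysed Diels–Alder reaction of chalcone 5 with dienyl flavonol A1 (from 14 by Suzuki–Miyaura coupling). The diene terminus then carries a 2,6-dioxygenated aryl group, which gives no structural basis for a strong endo or exo preference. The needed exo adduct 16 would form together with its C3 epimer A2, and C3 cannot be corrected afterwards. In the chosen plan the terminus carries a small acetoxy group, the ordinary endo preference is used, and inversion gives the all-trans array. The step count is the same. This plan is kept as the fallback for the key step.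

Alternative 2: Cut C3–C3′ as a conjugate addition and C1–CH3 as a cross-coupling. Copper-mediated 1,4-addition of arylzinc 15 to enone A3, trapping of the enolate as triflate A4 and a methyl coupling would complete the skeleton. Attack on the cyclohexenone half-chair is axial. With the C5 aryl group equatorial, this puts the new aryl group trans to it, whereas the C4 aroyl group asks for the other face, so the 3,5-cis product A4 is the disfavoured one. In addition, the C4–H of A3 is a vinylogous β-dicarbonyl proton that an organometallic would remove, two more steps are needed, and A3 has no evident catalytic asymmetric source.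

Alternative 3: Cut C3–C4 and C4–C5. A double Michael addition of acetophenone 4 to cross-conjugated dienone A5 would give cyclohexanone A6 under thermodynamic control, with the correct all-equatorial relative configuration. However, A5 is nearly mirror-symmetric (its two enone arms differ only in remote aryl substituents), so a catalyst has no handle for enantioselection and A6 would be racemic. The C1 ketone of A6 would then have to become C1(CH3)=C2 by enolisation toward C2 and not C6, which nothing in A6 biases.

Key step: step 10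

Assumption: the BINOL antipode meant is the one that gives the 4R,5S configuration of 8 in the known 2′-hydroxychalcone series.

## Route

Step 1
Reactants: 1 2,4-dihydroxybenzaldehyde
Product: 2 2,4-bis(methoxymethoxy)benzaldehyde
Conditions: NaH, MOMCl, DMF, 0 °C to rt
Reagents that add atoms: chloromethyl methyl ether (MOMCl), COCCl
Why: Williamson etherification; NaH deprotonates both phenols, including the hydrogen-bonded 2-OH. MOM ethers withstand the bases, organometallics and Lewis acid of steps 3–10 and direct the lithiation of step 6.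

Step 2
Reactants: 3 1-(2,4-dihydroxyphenyl)ethan-1-one
Product: 4 1-[2-hydroxy-4-(methoxymethoxy)phenyl]ethan-1-one
Conditions: MOMCl (1.1 equiv), K2CO3, acetone, rt
Reagents that add atoms: chloromethyl methyl ether (MOMCl), COCCl
Why: Mild-base Williamson etherification is selective for the 4-OH because the 2-OH is locked in a hydrogen bond to the ketone. The free 2-OH is needed for boron chelation in step 5 and for pyranone closure in step 8.

Step 3
Reactants: 4 1-[2-hydroxy-4-(methoxymethoxy)phenyl]ethan-1-one; 2 2,4-bis(methoxymethoxy)benzaldehyde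
Product: 5 (2E)-3-[2,4-bis(methoxymethoxy)phenyl]-1-[2-hydroxy-4-(methoxymethoxy)phenyl]prop-2-en-1-one
Conditions: KOH (aq), EtOH, rt
Reagents that add atoms: none
Why: Claisen–Schmidt condensation (aldol addition, E1cB dehydration) should give the E-enone, the thermodynamic geometry. The aldehyde has no α-hydrogen and the ketone enolises only at its methyl group.

Step 4
Reactants: 6 3-methylbut-2-enal
Product: 7 (1E)-3-methylbuta-1,3-dien-1-yl acetate
Conditions: isopropenyl acetate, p-TsOH (cat.), Cu(OAc)2 (trace, inhibitor), reflux, acetone distilled off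
Reagents that add atoms: isopropenyl acetate, CC(=C)OC(C)=O
Why: Acid-catalysed enol ester exchange traps the only possible dienol of 6 (γ-deprotonation) as its acetate. The E isomer should predominate and is the one that reacts in step 5.

Step 5
Reactants: 5 (2E)-3-[2,4-bis(methoxymethoxy)phenyl]-1-[2-hydroxy-4-(methoxymethoxy)phenyl]prop-2-en-1-one; 7 (1E)-3-methylbuta-1,3-dien-1-yl acetate
Product: 8 (1S,5S,6R)-5-[2,4-bis(methoxymethoxy)phenyl]-6-[2-hydroxy-4-(methoxymethoxy)benzoyl]-3-methylcyclohex-2-en-1-yl acetate
Conditions: BINOL (25 mol %, whichever enantiomer leads to the 4R,5S adduct), B(OPh)3 (25 mol %), 5 Å MS, PhCF3, rt to 40 °C, 7 (3 equiv)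
Reagents that add atoms: none
Why: Asymmetric Diels–Alder reaction of a 2′-hydroxychalcone activated as its chiral BINOL borate chelate: the chelate fixes the enone s-cis and lowers its LUMO, and the binaphthyl shields one face, which sets C4 and C5 (trans from the E-alkene; 4R,5S). The unsubstituted diene terminus, with the largest HOMO coefficient, bonds to the β-carbon, and the Alder endo rule with the small acetoxy group should place the C3 acetoxy group cis to the C4 aroyl group (3S).

Step 6
Reactants: 2 2,4-bis(methoxymethoxy)benzaldehyde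
Product: 11 3-iodo-2,4-bis(methoxymethoxy)benzaldehyde, via lithium aminoalkoxide 9 (not isolated), via aryllithium 10 (not isolated)
Conditions: N-methylpiperazine, n-BuLi, THF, −20 °C; then 2; then n-BuLi, −20 to 0 °C; I2, −78 °C to rt; aq NH4Cl
Reagents that add atoms: iodine, II
Why: Directed ortho-metalation: lithium N-methylpiperazide adds to the aldehyde to give α-amino alkoxide 9, which masks the carbonyl, and n-BuLi then removes the proton between the two MOM ethers, the site activated by both, to give 10. Iodine quenches the aryllithium and aqueous work-up releases the aldehyde.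

Step 7
Reactants: 11 3-iodo-2,4-bis(methoxymethoxy)benzaldehyde; 4 1-[2-hydroxy-4-(methoxymethoxy)phenyl]ethan-1-one
Product: 12 (2E)-1-[2-hydroxy-4-(methoxymethoxy)phenyl]-3-[3-iodo-2,4-bis(methoxymethoxy)phenyl]prop-2-en-1-one
Conditions: KOH (aq), EtOH, rt
Reagents that add atoms: none
Why: Claisen–Schmidt condensation as in step 3; the aryl iodide and the MOM ethers are inert to ethanolic KOH.

Step 8
Reactants: 12 (2E)-1-[2-hydroxy-4-(methoxymethoxy)phenyl]-3-[3-iodo-2,4-bis(methoxymethoxy)phenyl]prop-2-en-1-one
Product: 13 3-hydroxy-2-[3-iodo-2,4-bis(methoxymethoxy)phenyl]-7-(methoxymethoxy)-4H-chromen-4-one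
Conditions: H2O2 (30% aq), NaOH (aq), MeOH, 0 °C to rt
Reagents that add atoms: hydrogen peroxide, OO
Why: Algar–Flynn–Oyamada reaction: alkaline hydrogen peroxide epoxidises the enone, the 2′-phenoxide opens the epoxide at the β-carbon, and the dihydroflavonol is oxidised in the flask to the 3-hydroxychromenone. The ketone-bearing ring has no 6′-substituent, the case in which flavonol formation wins over aurone formation.

Step 9
Reactants: 13 3-hydroxy-2-[3-iodo-2,4-bis(methoxymethoxy)phenyl]-7-(methoxymethoxy)-4H-chromen-4-one
Product: 14 2-[3-iodo-2,4-bis(methoxymethoxy)phenyl]-3,7-bis(methoxymethoxy)-4H-chromen-4-one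
Conditions: MOMCl, iPr2NEt, CH2Cl2, 0 °C to rt
Reagents that add atoms: chloromethyl methyl ether (MOMCl), COCCl
Why: O-Alkylation of the enolic 3-OH removes the one acidic proton of the flavonol half, which would otherwise quench the arylzinc reagent of step 10.

Step 10
Reactants: 14 2-[3-iodo-2,4-bis(methoxymethoxy)phenyl]-3,7-bis(methoxymethoxy)-4H-chromen-4-one; 8 (1S,5S,6R)-5-[2,4-bis(methoxymethoxy)phenyl]-6-[2-hydroxy-4-(methoxymethoxy)benzoyl]-3-methylcyclohex-2-en-1-yl acetate
Product: 16 2-{3-[(1R,5S,6R)-5-[2,4-bis(methoxymethoxy)phenyl]-6-[2-hydroxy-4-(methoxymethoxy)benzoyl]-3-methylcyclohex-2-en-1-yl]-2,4-bis(methoxymethoxy)phenyl}-3,7-bis(methoxymethoxy)-4H-chromen-4-one, via arylzinc iodide 15 (not isolated)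
Conditions: Zn dust, LiCl, THF, 50 °C, excess Zn removed; then 8, Pd2(dba)3 (2.5 mol %), P(2-furyl)3 (10 mol %), THF, 0 °C to rt
Reagents that add atoms: none
Why: Zinc inserts into the C–I bond of 14 (LiCl keeps arylzinc 15 in solution); zerovalent palladium then ionises the pseudo-axial allylic acetate of 8 from the face opposite the leaving group, giving an η3-allylpalladium unit over C1–C2–C3 with the metal anti to the C4 aroyl group, and transmetalation from zinc followed by reductive elimination delivers the aryl group from the metal side. The closest known reaction type is the Negishi-type palladium-catalysed coupling of cyclic allylic acetates with arylzinc halides, which runs with net inversion. No ring is closed. The one new stereocentre, C3, is controlled by the C–O configuration set in step 5: inversion turns the acetoxy group cis to the aroyl group into an aryl group trans to it and cis to the C5 aryl group, the all-trans 3R,4R,5S array. Regioselectivity for C3 over C1 is needed and is secured by the methyl group on C1, since reductive elimination goes to the less substituted allyl terminus and restores C1=C2. Chemoselectivity against loss of acetic acid across C3–C4 is needed; it is helped by the absence of added base, by capture of acetate by zinc, and by the C4 hydrogen lying syn to palladium in the allyl complex, where base-induced anti elimination cannot use it. Material of the exo series, whose C–O bond is pseudo-equatorial, should ionise more slowly and to the hindered face, so the coupling selects the endo acetate. The arylzinc halide tolerates the chromenone, the aryl ketone and the chelated phenol of 8.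

Step 11
Reactants: 16 2-{3-[(1R,5S,6R)-5-[2,4-bis(methoxymethoxy)phenyl]-6-[2-hydroxy-4-(methoxymethoxy)benzoyl]-3-methylcyclohex-2-en-1-yl]-2,4-bis(methoxymethoxy)phenyl}-3,7-bis(methoxymethoxy)-4H-chromen-4-one
Product: 17 2-{3-[(1R,5S,6R)-6-(2,4-dihydroxybenzoyl)-5-(2,4-dihydroxyphenyl)-3-methylcyclohex-2-en-1-yl]-2,4-dihydroxyphenyl}-3,7-dihydroxy-4H-chromen-4-one
Conditions: TMSOTf, 2,2′-bipyridyl, CH2Cl2, 0 °C to rt; then H2O
Reagents that add atoms: none
Why: Buffered Lewis-acid cleavage of aryl MOM ethers: TMSOTf/2,2′-bipyridyl converts each ArOCH2OCH3 into ArOSiMe3 and a methoxymethylpyridinium salt, and water then hydrolyses the silyl ethers. No free Brønsted acid is present, which should protect the C1=C2 bond, and no stereocentre is touched.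

## Compound list

1 | 2,4-dihydroxybenzaldehyde | O=Cc1ccc(O)cc1O | starting material
2 | 2,4-bis(methoxymethoxy)benzaldehyde | COCOc1ccc(C=O)c(OCOC)c1 | intermediate
3 | 1-(2,4-dihydroxyphenyl)ethan-1-one | CC(=O)c1ccc(O)cc1O | starting material
4 | 1-[2-hydroxy-4-(methoxymethoxy)phenyl]ethan-1-one | CC(=O)c1ccc(OCOC)cc1O | intermediate
5 | (2E)-3-[2,4-bis(methoxymethoxy)phenyl]-1-[2-hydroxy-4-(methoxymethoxy)phenyl]prop-2-en-1-one | COCOc1ccc(C(=O)/C=C/c2ccc(OCOC)cc2OCOC)c(O)c1 | intermediate
6 | 3-methylbut-2-enal | CC(C)=CC=O | starting material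
7 | (1E)-3-methylbuta-1,3-dien-1-yl acetate | CC(=C)/C=C/OC(C)=O | intermediate
8 | (1S,5S,6R)-5-[2,4-bis(methoxymethoxy)phenyl]-6-[2-hydroxy-4-(methoxymethoxy)benzoyl]-3-methylcyclohex-2-en-1-yl acetate | CC1=C[C@H](OC(C)=O)[C@H](C(=O)c2ccc(OCOC)cc2O)[C@@H](c2ccc(OCOC)cc2OCOC)C1 | intermediate
9 | lithium [2,4-bis(methoxymethoxy)phenyl](4-methylpiperazin-1-yl)methanolate | COCOc1ccc(C([O-])N2CCN(C)CC2)c(OCOC)c1.[Li+] | intermediate
10 | lithium [3-lithio-2,4-bis(methoxymethoxy)phenyl](4-methylpiperazin-1-yl)methanolate | [Li]c1c(OCOC)ccc(C([O-])N2CCN(C)CC2)c1OCOC.[Li+] | intermediate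
11 | 3-iodo-2,4-bis(methoxymethoxy)benzaldehyde | COCOc1ccc(C=O)c(OCOC)c1I | intermediate
12 | (2E)-1-[2-hydroxy-4-(methoxymethoxy)phenyl]-3-[3-iodo-2,4-bis(methoxymethoxy)phenyl]prop-2-en-1-one | COCOc1ccc(C(=O)/C=C/c2ccc(OCOC)c(I)c2OCOC)c(O)c1 | intermediate
13 | 3-hydroxy-2-[3-iodo-2,4-bis(methoxymethoxy)phenyl]-7-(methoxymethoxy)-4H-chromen-4-one | O=c1c(O)c(-c2ccc(OCOC)c(I)c2OCOC)oc2cc(OCOC)ccc12 | intermediate
14 | 2-[3-iodo-2,4-bis(methoxymethoxy)phenyl]-3,7-bis(methoxymethoxy)-4H-chromen-4-one | O=c1c(OCOC)c(-c2ccc(OCOC)c(I)c2OCOC)oc2cc(OCOC)ccc12 | intermediate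
15 | {3-[3,7-bis(methoxymethoxy)-4-oxo-4H-chromen-2-yl]-2,6-bis(methoxymethoxy)phenyl}zinc iodide | O=c1c(OCOC)c(-c2ccc(OCOC)c([Zn]I)c2OCOC)oc2cc(OCOC)ccc12 | intermediate
16 | 2-{3-[(1R,5S,6R)-5-[2,4-bis(methoxymethoxy)phenyl]-6-[2-hydroxy-4-(methoxymethoxy)benzoyl]-3-methylcyclohex-2-en-1-yl]-2,4-bis(methoxymethoxy)phenyl}-3,7-bis(methoxymethoxy)-4H-chromen-4-one | CC1=C[C@@H](c2c(OCOC)ccc(-c3oc4cc(OCOC)ccc4c(=O)c3OCOC)c2OCOC)[C@H](C(=O)c2ccc(OCOC)cc2O)[C@@H](c2ccc(OCOC)cc2OCOC)C1 | intermediate
17 | 2-{3-[(1R,5S,6R)-6-(2,4-dihydroxybenzoyl)-5-(2,4-dihydroxyphenyl)-3-methylcyclohex-2-en-1-yl]-2,4-dihydroxyphenyl}-3,7-dihydroxy-4H-chromen-4-one (CNP0190989.1) | CC1=C[C@@H](c2c(O)ccc(-c3oc4cc(O)ccc4c(=O)c3O)c2O)[C@H](C(=O)c2ccc(O)cc2O)[C@@H](c2ccc(O)cc2O)C1 | target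

## Step count and risks

Total step count: 11

Longest linear sequence: 7 steps (1, 6, 7, 8, 9, 10, 11)

Least certain steps:

Step 10 (key step). The most likely failure is loss of acetic acid across C3–C4, from 8 itself or from the allylpalladium intermediate, outpacing a slow transmetalation of the doubly ortho-substituted arylzinc; the C4 hydrogen is α to the ketone and the product of elimination is a conjugated dienone. A second risk is partial loss of stereospecificity if the allylpalladium faces exchange. Fallback by known chemistry, from 14: Suzuki–Miyaura coupling of 14 with commercial (E)-4,4,5,5-tetramethyl-2-(3-methylbuta-1,3-dien-1-yl)-1,3,2-dioxaborolane (Pd(PPh3)4, K2CO3, dioxane–water) should give 2-{2,4-bis(methoxymethoxy)-3-[(1E)-3-methylbuta-1,3-dien-1-yl]phenyl}-3,7-bis(methoxymethoxy)-4H-chromen-4-one F1. Its Diels–Alder reaction with chalcone 5 under the borate conditions of step 5 builds the cyclohexene directly, and the all-trans adduct, separated by chromatography, is 16, where the route is rejoined; steps 4, 5 and the zinc chemistry are bypassed.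

Step 5. Poor endo/exo or facial selectivity may result because an oxygenated diene has not the same steric profile as the dienes known in this catalysis. Lewis-acid-promoted loss of acetic acid from the β-acetoxy ketone and polymerisation of the dienyl acetate are further risks. Fallback, from 6 and 5: prenal 6 is converted (TBSOTf, Et3N) into the silyl dienol ether tert-butyl(dimethyl){[(1E)-3-methylbuta-1,3-dien-1-yl]oxy}silane F2, a more electron-rich diene whose adduct has no acyloxy leaving group. The same borate-catalysed cycloaddition with 5, at lower temperature, should give tert-butyl{[(1S,5S,6R)-5-[2,4-bis(methoxymethoxy)phenyl]-6-[2-hydroxy-4-(methoxymethoxy)benzoyl]-3-methylcyclohex-2-en-1-yl]oxy}dimethylsilane F3. Exchange of silyl for acetyl (Ac2O, FeCl3 cat., 0 °C), which leaves the C3–O bond untouched, returns to 8.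

Step 11. Once the ring-B phenols are free, any adventitious acid may add one of them to C1=C2 (cyclic ether formation) or promote ketal formation with the C4 ketone; the hindered MOM ethers flanking C3′ may also be cleaved incompletely. Fallback, from 14, keeps ring B masked as acetates until the very end. Acid methanolysis of the robust iodide 14 (HCl, MeOH) gives 2-(2,4-dihydroxy-3-iodophenyl)-3,7-dihydroxy-4H-chromen-4-one F4, and acetylation (Ac2O, pyridine) gives 2-[2,4-bis(acetyloxy)-3-iodophenyl]-4-oxo-4H-chromene-3,7-diyl diacetate F5. Zinc insertion as in step 10 gives {2,6-bis(acetyloxy)-3-[3,7-bis(acetyloxy)-4-oxo-4H-chromen-2-yl]phenyl}zinc iodide F6, which is coupled with 8 to 2-{2,4-bis(acetyloxy)-3-[(1R,5S,6R)-5-[2,4-bis(methoxymethoxy)phenyl]-6-[2-hydroxy-4-(methoxymethoxy)benzoyl]-3-methylcyclohex-2-en-1-yl]phenyl}-4-oxo-4H-chromene-3,7-diyl diacetate F7. The three MOM ethers are removed as in step 11 while ring B is still acetylated, giving 2-{2,4-bis(acetyloxy)-3-[(1R,5S,6R)-6-(2,4-dihydroxybenzoyl)-5-(2,4-dihydroxyphenyl)-3-methylcyclohex-2-en-1-yl]phenyl}-4-oxo-4H-chromene-3,7-diyl diacetate F8. Methanolysis of the acetates (K2CO3, MeOH, rt) then gives 17.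

Step 6. Lithiation may compete at other ring positions, or n-BuLi may add to aldehyde that was not fully masked. Fallback, from 1: electrophilic iodination (I2, HIO3, aqueous EtOH), directed by the chelated hydroxyl to the carbon between the two oxygens, should give 2,4-dihydroxy-3-iodobenzaldehyde F9, and NaH/MOMCl then gives 11.

## Further compounds

F1 | step 10 | 2-{2,4-bis(methoxymethoxy)-3-[(1E)-3-methylbuta-1,3-dien-1-yl]phenyl}-3,7-bis(methoxymethoxy)-4H-chromen-4-one | CC(=C)/C=C/c1c(OCOC)ccc(-c2oc3cc(OCOC)ccc3c(=O)c2OCOC)c1OCOC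
F2 | step 5 | tert-butyl(dimethyl){[(1E)-3-methylbuta-1,3-dien-1-yl]oxy}silane | CC(=C)/C=C/O[Si](C)(C)C(C)(C)C
F3 | step 5 | tert-butyl{[(1S,5S,6R)-5-[2,4-bis(methoxymethoxy)phenyl]-6-[2-hydroxy-4-(methoxymethoxy)benzoyl]-3-methylcyclohex-2-en-1-yl]oxy}dimethylsilane | CC1=C[C@H](O[Si](C)(C)C(C)(C)C)[C@H](C(=O)c2ccc(OCOC)cc2O)[C@@H](c2ccc(OCOC)cc2OCOC)C1
F4 | step 11 | 2-(2,4-dihydroxy-3-iodophenyl)-3,7-dihydroxy-4H-chromen-4-one | O=c1c(O)c(-c2ccc(O)c(I)c2O)oc2cc(O)ccc12
F5 | step 11 | 2-[2,4-bis(acetyloxy)-3-iodophenyl]-4-oxo-4H-chromene-3,7-diyl diacetate | O=c1c(OC(C)=O)c(-c2ccc(OC(C)=O)c(I)c2OC(C)=O)oc2cc(OC(C)=O)ccc12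
F6 | step 11 | {2,6-bis(acetyloxy)-3-[3,7-bis(acetyloxy)-4-oxo-4H-chromen-2-yl]phenyl}zinc iodide | O=c1c(OC(C)=O)c(-c2ccc(OC(C)=O)c([Zn]I)c2OC(C)=O)oc2cc(OC(C)=O)ccc12
F7 | step 11 | 2-{2,4-bis(acetyloxy)-3-[(1R,5S,6R)-5-[2,4-bis(methoxymethoxy)phenyl]-6-[2-hydroxy-4-(methoxymethoxy)benzoyl]-3-methylcyclohex-2-en-1-yl]phenyl}-4-oxo-4H-chromene-3,7-diyl diacetate | CC1=C[C@@H](c2c(OC(C)=O)ccc(-c3oc4cc(OC(C)=O)ccc4c(=O)c3OC(C)=O)c2OC(C)=O)[C@H](C(=O)c2ccc(OCOC)cc2O)[C@@H](c2ccc(OCOC)cc2OCOC)C1
F8 | step 11 | 2-{2,4-bis(acetyloxy)-3-[(1R,5S,6R)-6-(2,4-dihydroxybenzoyl)-5-(2,4-dihydroxyphenyl)-3-methylcyclohex-2-en-1-yl]phenyl}-4-oxo-4H-chromene-3,7-diyl diacetate | CC1=C[C@@H](c2c(OC(C)=O)ccc(-c3oc4cc(OC(C)=O)ccc4c(=O)c3OC(C)=O)c2OC(C)=O)[C@H](C(=O)c2ccc(O)cc2O)[C@@H](c2ccc(O)cc2O)C1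
F9 | step 6 | 2,4-dihydroxy-3-iodobenzaldehyde | O=Cc1ccc(O)c(I)c1O
A1 | alternative 1 | 2-{2,4-bis(methoxymethoxy)-3-[(1E)-3-methylbuta-1,3-dien-1-yl]phenyl}-3,7-bis(methoxymethoxy)-4H-chromen-4-one | CC(=C)/C=C/c1c(OCOC)ccc(-c2oc3cc(OCOC)ccc3c(=O)c2OCOC)c1OCOC
A2 | alternative 1 | 2-{3-[(1S,5S,6R)-5-[2,4-bis(methoxymethoxy)phenyl]-6-[2-hydroxy-4-(methoxymethoxy)benzoyl]-3-methylcyclohex-2-en-1-yl]-2,4-bis(methoxymethoxy)phenyl}-3,7-bis(methoxymethoxy)-4H-chromen-4-one | CC1=C[C@H](c2c(OCOC)ccc(-c3oc4cc(OCOC)ccc4c(=O)c3OCOC)c2OCOC)[C@H](C(=O)c2ccc(OCOC)cc2O)[C@@H](c2ccc(OCOC)cc2OCOC)C1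
A3 | alternative 2 | (4S,5S)-4-[2,4-bis(methoxymethoxy)benzoyl]-5-[2,4-bis(methoxymethoxy)phenyl]cyclohex-2-en-1-one | O=C1C=C[C@H](C(=O)c2ccc(OCOC)cc2OCOC)[C@@H](c2ccc(OCOC)cc2OCOC)C1
A4 | alternative 2 | (3R,4R,5S)-4-[2,4-bis(methoxymethoxy)benzoyl]-5-[2,4-bis(methoxymethoxy)phenyl]-3-{3-[3,7-bis(methoxymethoxy)-4-oxo-4H-chromen-2-yl]-2,6-bis(methoxymethoxy)phenyl}cyclohex-1-en-1-yl trifluoromethanesulfonate | O=S(=O)(OC1=C[C@@H](c2c(OCOC)ccc(-c3oc4cc(OCOC)ccc4c(=O)c3OCOC)c2OCOC)[C@H](C(=O)c2ccc(OCOC)cc2OCOC)[C@@H](c2ccc(OCOC)cc2OCOC)C1)C(F)(F)F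
A5 | alternative 3 | (1E,4E)-1-[2,4-bis(methoxymethoxy)phenyl]-5-[3-(1,3-dioxolan-2-yl)-2,6-bis(methoxymethoxy)phenyl]penta-1,4-dien-3-one | O=C(/C=C/c1ccc(OCOC)cc1OCOC)/C=C/c1c(OCOC)ccc(C2OCCO2)c1OCOC
A6 | alternative 3 | rac-(3R,4R,5S)-5-[2,4-bis(methoxymethoxy)phenyl]-3-[3-(1,3-dioxolan-2-yl)-2,6-bis(methoxymethoxy)phenyl]-4-[2-hydroxy-4-(methoxymethoxy)benzoyl]cyclohexan-1-one (one enantiomer drawn) | O=C1C[C@@H](c2c(OCOC)ccc(C3OCCO3)c2OCOC)[C@H](C(=O)c2ccc(OCOC)cc2O)[C@@H](c2ccc(OCOC)cc2OCOC)C1
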